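## Analysis of the target

CNP0249420.1 (23) is a 2,3-dihydro-1,4-benzodioxine. Its benzo ring (ring B) is fused to a dioxane that carries a free carboxyl group at C2 and a 3,4-dihydroxyphenyl group (ring C) at C3, and C7 bears an (E)-propenoate esterified with (R)-3-(4-hydroxy-3-methoxyphenyl)lactic acid (ring A). O1, bonded to C2, is meta to the propenoate and O4, bonded to C3, is para to it, so the two ring oxygens are not interchangeable. There are three stereocentres: C2 and C3 are both S, which puts carboxyl and aryl on the same face of the dioxane (cis), and the lactate carbon is R and too remote to steer the ring centres. The cis arrangement is the less stable one and can be lost in two ways: C2–H becomes acidic whenever the C2 carboxyl is an ester, and C3–O4 is a benzylic aryl ether para to a phenol, which acid can ionise and base can open through a quinone methide. The catechol oxidises easily, and the cinnamate ester of an α-carboxy alcohol rules out hydroxide, strong nucleophiles and hydrogenation. The task is therefore to set cis C2/C3 in absolute terms, with each oxygen on the right carbon, without ever letting either centre equilibrate. The strategy rests on one feature: C2 with its carboxyl and C3 with its benzylic oxygen are the two ends of a β-hydroxy acid. Closing them gives a 3-aryloxy-4-aryl-oxetan-2-one that already has O1 on C2, and displacement of the lactone oxygen at C3 by O4 of ring B converts the cis lactone into the cis acid.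

## Retrosynthetic reasoning

**Protecting groups (23 ⇒ 22 ⇒ 21).** No skeletal bond is cut in the last two operations. Target 23 is released from 22 by cleaving two aryl acetates, and 22 comes from 21 by acidolysis of the tert-butyl ester and the methoxymethyl ether. The acetates stay on ring C until the acid step is over, because an acylated ring C cannot stabilise a cation at C3, so the C3–O4 bond and the cis relationship survive the acid. As aryl esters they then leave under near-neutral conditions that the alkyl cinnamate tolerates.

**O4–C3 (21 ⇒ 20).** The dioxane is opened at the bond between O4 and benzylic C3, and the C2 carboxyl is folded back onto C3, giving β-lactone 20 with a free O4–H. The cut is made here and not at O1–C2 because C3 is the carbon at which an SN2 displacement is feasible (benzylic, strained leaving group), whereas C2, next to a carbonyl, is where configuration is most easily lost. Three things are gained: the acid emerges free and at the right oxidation level, C2 is a non-enolisable carboxylate from the moment the ring exists, and the cis acid follows by inversion from the cis lactone, which is the diastereomer that ketene–aldehyde cycloadditions give. The forward reaction must send the phenoxide to the alkyl carbon and not the carbonyl, and it must be a clean SN2 process.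

**O4 protection (20 ⇒ 19).** The phenol must be masked while the lactone is made, since a free phenol would be acylated by the activated acid. A 4-methoxybenzyl ether is chosen because it is removed oxidatively at neutral pH, where the lactone, the aryl acetates and the acid-labile groups all survive.

**C2–C3 and the lactone C–O bond (19 ⇒ 15 + 16).** The four-membered ring is divided into the aryloxyketene derived from acid 15 and aldehyde 16. This disconnection makes both stereocentres in one catalytic step, gives the cis lactone directly and joins the two halves late. The forward reaction needs a catalyst that overrides any bias from the remote lactate centre and an acid activation that spares the acid-labile groups.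

**The propenoate C=C (15 ⇒ 14 ⇒ 13 + 9).** Acid 15 is the deallylated form of ester 14, which is cut at the alkene into aldehyde 13 and phosphonate 9. Cutting the alkene and not the ester C–O bond avoids acylating a hindered α-hydroxy ester with a free cinnamic acid, and the lactate unit arrives as a stabilised phosphonate that gives the E-alkene under mild base. The allyl ester carried by 13 and 14 is orthogonal to every other group present.

**Ring B (13 ⇒ 11 + 12; 11 ⇒ 10).** The O1–CH2 bond is cut to phenol 11 and bromoacetate 12, which supplies C2 and its carboxyl carbon; 11 is the 4-O-(4-methoxybenzyl) ether of 10. The more acidic phenol of 10, para to the formyl group, reacts first and becomes O4, and the other becomes O1. The regiochemistry of the dioxane is thus settled on a commercial catechol aldehyde by two ordinary alkylations.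

**The lactate unit (9 ⇒ 7 + 8; 7 ⇒ 6 ⇒ 5 ⇒ 2 + 3; 2 ⇒ 1).** Phosphonate 9 is the ester of alcohol 7 with acid 8. Alcohol 7 is traced through acid 6 to methyl ester 5, which is cut between ring A and the benzylic CH2 into the aryl Grignard reagent from bromide 2 and the enantiopure epoxide 3; 2 is the protected form of phenol 1. The stereocentre is bought, so no asymmetric step is spent on it. The ester is changed from methyl to tert-butyl because a methyl ester could not be removed at the end beside the cinnamate ester, whereas a tert-butyl ester leaves together with the methoxymethyl ether.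

**Aldehyde 16 (16 ⇒ 10).** Acetylation of 10. The acetates activate the aldehyde for the cycloaddition, keep C3 from ionising in the key step and in the acid step, and come off last without acid or strong base.

## Alternatives that were turned down

**Alternative 1:** Ring B is built instead of bought. The C4a–C8a and C7–C8 bonds are cut, so that ring B arises from a 2-pyrone held on the C3 oxygen (O4) and an ethynyl ether on the C2 oxygen (O1) of a preformed C2–C3 diol unit. In the forward direction, heating makes the alkyne add across C3 and C6 of the pyrone in an intramolecular Diels–Alder reaction; the carboxyl bridge is then extruded and the aromatic ring appears, giving methyl (2R,3S)-3-[3,4-bis(methoxymethoxy)phenyl]-2-[(tert-butyldimethylsilyloxy)methyl]-2,3-dihydro-1,4-benzodioxine-7-carboxylate A1.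
- For: both stereocentres are fixed in an open-chain unit beforehand and no bond to either is made or broken in the key step, so the cis relationship cannot leak. On this point the plan is safer than the chosen one. The tether also fixes the regiochemistry, and the step needs no reagent.
- Against: A1 has C2 at the alcohol oxidation level and C7 as a benzoate. Reaching the target needs desilylation and two oxidations through a C2 aldehyde that is α to O1 and cis to the aryl group, a very epimerisable intermediate, then reduction, oxidation and olefination at C7. An ynol ether on a secondary alkoxide and the oxygenated pyrone add further steps.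
- Comparison: the chosen route has C2 as a carboxyl from the start, brings the complete ester side chain into the key step and is considerably shorter. In exchange it accepts that the ring closure itself is stereochemically demanding.

**Alternative 2:** Both O1–C2 and O4–C3 are cut at once. The forward step is a hetero-Diels–Alder reaction of an ortho-quinone of ring B, generated in situ, acting as an oxygen heterodiene toward a (Z)-cinnamate ester under a chiral bis(oxazoline) complex of divalent copper; it gives prop-2-enyl (2S,3S)-3-[3,4-bis(prop-2-enyloxy)phenyl]-7-formyl-2,3-dihydro-1,4-benzodioxine-2-carboxylate A2.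
- For: two bonds, the ring and both stereocentres form in one step, the cis relationship follows from the Z geometry by suprafacial addition, and the formyl group is ready for olefination. The all-allyl protection would fall in one neutral palladium step. In convergence and step economy this plan is stronger than the chosen one.
- Against: the two quinone oxygens differ only by being meta or para to the formyl group, so which one bonds to C2 is poorly controlled. The electron-poor heterodiene is mismatched with an acrylate-type alkene, and a stepwise zwitterionic path or Lewis-acid isomerisation of the Z-alkene would give the trans product. Enantiocontrol by the copper complex has no close model, and the formyl-substituted quinone is prone to self-reaction.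
- Comparison: three selectivities would have to be won in one untested step. The chosen route places each oxygen by a separate, unambiguous alkylation and derives the absolute configuration from a catalytic cycloaddition with a known stereochemical model.

**Alternative 3:** O1–C2 and C2–C3 are cut, so that C2 with its ester is inserted as a carbene into a 2-aryl-1,3-benzodioxole acetal that already carries the full side chain. A chiral dirhodium tetracarboxylate transfers the carbene from a diazoacetate ester to acetal oxygen O1, and a 1,2-shift of the acetal carbon from oxygen to the ylide carbon (Stevens rearrangement) expands the dioxole to the dioxane, giving tert-butyl (2S,3S)-3-[3,4-bis(tert-butyldimethylsilyloxy)phenyl]-7-{(E)-3-[(R)-1-tert-butoxy-3-(4-(tert-butyldimethylsilyloxy)-3-methoxyphenyl)-1-oxopropan-2-yl]oxy-3-oxoprop-1-enyl}-2,3-dihydro-1,4-benzodioxine-2-carboxylate A3.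
- For: the acetal comes from a catechol and an aldehyde in one step, the ring expansion is the last skeletal event, and A3 needs only fluoride and acid to reach the target. This is the shortest of all the plans.
- Against: the two acetal oxygens are nearly equivalent, so ylide formation at O1 instead of O4 is not assured. The 1,2-shift of oxonium ylides runs through radical or ion pairs, so neither the configuration of migrating C3 nor the cis/trans relationship is reliably transmitted, and the catalyst may have left the ylide before the shift. Cyclopropanation of the propenoate, addition to the electron-rich arenes (Büchner reaction) and insertion into the benzylic C–H bonds of ring A compete.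
- Comparison: the chosen route is longer, but C3 is set by a stereospecific displacement whose outcome follows from the geometry of an isolable precursor.

Key step: step 13

Assumption: the sense of induction of the quinidine-derived catalyst in step 11 is taken from the cinchona-catalysed cycloadditions of simple ketenes with aldehydes; if the first run shows the opposite sense, O-trimethylsilylquinine replaces it with nothing else changed.

## Route

Step 1
Reactants: 1 4-bromo-2-methoxyphenol
Product: 2 4-bromo-2-methoxy-1-(methoxymethoxy)benzene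
Conditions: MOMCl, iPr2NEt, CH2Cl2, 0 °C to rt
Reagents that add atoms: chloromethyl methyl ether, COCCl
Why: O-alkylation of the phenol by the chloromethyl ether under amine base; the methoxymethyl ether masks the ring A phenol through the organometallic, basic and oxidative steps and leaves with acid at the end.

Step 2
Reactants: 2 4-bromo-2-methoxy-1-(methoxymethoxy)benzene; 3 methyl (2R)-oxirane-2-carboxylate
Product: 5 methyl (2R)-2-hydroxy-3-[3-methoxy-4-(methoxymethoxy)phenyl]propanoate, via arylmagnesium bromide 4 (not isolated)
Conditions: Mg, THF, 40 °C; then CuI (10 mol%), 3, THF, −40 to −20 °C; sat. aq. NH4Cl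
Reagents that add atoms: none
Why: Copper-catalysed SN2 opening of the epoxide by the aryl Grignard reagent at the unsubstituted carbon, which at low temperature is faster than addition to the methyl ester. The stereocentre of 3 is not involved and becomes the (R) carbinol carbon unchanged.

Step 3
Reactants: 5 methyl (2R)-2-hydroxy-3-[3-methoxy-4-(methoxymethoxy)phenyl]propanoate
Product: 6 (2R)-2-hydroxy-3-[3-methoxy-4-(methoxymethoxy)phenyl]propanoic acid
Conditions: LiOH·H2O, THF/H2O, 0 °C to rt; cold 1 M HCl to pH 3
Reagents that add atoms: lithium hydroxide, [Li+].[OH-]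
Why: Saponification of the methyl ester; an α-hydroxy ester hydrolyses at 0 °C without touching the stereocentre, and the aryl methoxymethyl ether tolerates the brief cold acidification.

Step 4
Reactants: 6 (2R)-2-hydroxy-3-[3-methoxy-4-(methoxymethoxy)phenyl]propanoic acid
Product: 7 tert-butyl (2R)-2-hydroxy-3-[3-methoxy-4-(methoxymethoxy)phenyl]propanoate
Conditions: tert-butyl 2,2,2-trichloroacetimidate, CH2Cl2/cyclohexane, rt
Reagents that add atoms: tert-butyl 2,2,2-trichloroacetimidate, CC(C)(C)OC(=N)C(Cl)(Cl)Cl
Why: Acid-selective tert-butylation: the carboxylic acid protonates the imidate, which then transfers the tert-butyl group to the carboxylate, while the secondary alcohol stays free because no Lewis acid promoter is added.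

Step 5
Reactants: 7 tert-butyl (2R)-2-hydroxy-3-[3-methoxy-4-(methoxymethoxy)phenyl]propanoate; 8 2-(diethoxyphosphoryl)acetic acid
Product: 9 tert-butyl (2R)-2-[2-(diethoxyphosphoryl)acetoxy]-3-[3-methoxy-4-(methoxymethoxy)phenyl]propanoate
Conditions: DCC, DMAP (cat.), CH2Cl2, 0 °C to rt
Reagents that add atoms: none
Why: Carbodiimide/DMAP (Steglich) esterification of the secondary alcohol with an unhindered acid; it places the two acrylate carbons on the lactate oxygen, so the cinnamate ester bond itself never has to be formed.

Step 6
Reactants: 10 3,4-dihydroxybenzaldehyde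
Product: 11 3-hydroxy-4-[(4-methoxyphenyl)methoxy]benzaldehyde
Conditions: 4-methoxybenzyl chloride (1.05 equiv), NaHCO3, NaI (cat.), DMF, 40 °C
Reagents that add atoms: 4-methoxybenzyl chloride, COc1ccc(CCl)cc1
Why: The hydroxyl para to the formyl group is the more acidic one, so NaHCO3 forms only its phenoxide and the benzyl halide alkylates the future O4 selectively (Williamson ether synthesis).

Step 7
Reactants: 11 3-hydroxy-4-[(4-methoxyphenyl)methoxy]benzaldehyde; 12 prop-2-enyl 2-bromoacetate
Product: 13 prop-2-enyl 2-{5-formyl-2-[(4-methoxyphenyl)methoxy]phenoxy}acetate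
Conditions: K2CO3, DMF, rt
Reagents that add atoms: none
Why: Williamson alkylation of the remaining phenol (the future O1) by the α-bromo ester brings in C2 and its carboxyl carbon. The allyl ester is chosen because zerovalent palladium can later remove it beside a tert-butyl ester, a cinnamate and two acid-labile ethers.

Step 8
Reactants: 13 prop-2-enyl 2-{5-formyl-2-[(4-methoxyphenyl)methoxy]phenoxy}acetate; 9 tert-butyl (2R)-2-[2-(diethoxyphosphoryl)acetoxy]-3-[3-methoxy-4-(methoxymethoxy)phenyl]propanoate
Product: 14 tert-butyl (2R)-2-{[(2E)-3-{4-[(4-methoxyphenyl)methoxy]-3-[2-oxo-2-(prop-2-enyloxy)ethoxy]phenyl}prop-2-enoyl]oxy}-3-[3-methoxy-4-(methoxymethoxy)phenyl]propanoate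
Conditions: LiCl, DBU, MeCN, 0 °C to rt
Reagents that add atoms: none
Why: Horner–Wadsworth–Emmons olefination in its LiCl/amine variant; the stabilised phosphonate anion gives the E-alkene, and the mild base leaves the allyl ester and the α-acyloxy ester stereocentre alone.

Step 9
Reactants: 14 tert-butyl (2R)-2-{[(2E)-3-{4-[(4-methoxyphenyl)methoxy]-3-[2-oxo-2-(prop-2-enyloxy)ethoxy]phenyl}prop-2-enoyl]oxy}-3-[3-methoxy-4-(methoxymethoxy)phenyl]propanoate
Product: 15 2-{5-[(1E)-3-{[(2R)-1-tert-butoxy-3-[3-methoxy-4-(methoxymethoxy)phenyl]-1-oxopropan-2-yl]oxy}-3-oxoprop-1-enyl]-2-[(4-methoxyphenyl)methoxy]phenoxy}acetic acid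
Conditions: Pd(PPh3)4 (5 mol%), morpholine, THF, rt; cold dilute HCl wash
Reagents that add atoms: none
Why: Zerovalent palladium ionises the allyl ester to a π-allyl complex that morpholine captures (Tsuji–Trost deallylation), which frees the aryloxyacetic acid without acid or hydroxide.

Step 10
Reactants: 10 3,4-dihydroxybenzaldehyde
Product: 16 4-formyl-1,2-phenylene diacetate
Conditions: Ac2O, pyridine, DMAP (cat.), CH2Cl2, 0 °C to rt
Reagents that add atoms: acetic anhydride, CC(=O)OC(C)=O
Why: Acetylation of both phenols; the acetoxy groups make the aldehyde more electrophilic for the cycloaddition and make ring C electron-poor for the key step and the later acid step.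

Step 11
Reactants: 15 2-{5-[(1E)-3-{[(2R)-1-tert-butoxy-3-[3-methoxy-4-(methoxymethoxy)phenyl]-1-oxopropan-2-yl]oxy}-3-oxoprop-1-enyl]-2-[(4-methoxyphenyl)methoxy]phenoxy}acetic acid; 16 4-formyl-1,2-phenylene diacetate
Product: 19 tert-butyl (2R)-2-{[(2E)-3-{3-{[(3S,4R)-4-(3,4-diacetoxyphenyl)-2-oxooxetan-3-yl]oxy}-4-[(4-methoxyphenyl)methoxy]phenyl}prop-2-enoyl]oxy}-3-[3-methoxy-4-(methoxymethoxy)phenyl]propanoate, via acyl chloride 17 (not isolated), via aryloxyketene 18 (not isolated)
Conditions: 1-chloro-N,N,2-trimethylprop-1-en-1-amine, CH2Cl2, 0 °C to rt; then added slowly to 16 (2 equiv), O-trimethylsilylquinidine (15 mol%), LiClO4 (2 equiv), iPr2NEt (2.5 equiv), CH2Cl2/Et2O, −78 °C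
Reagents that add atoms: none
Why: The acyl chloride, made under neutral conditions so that the methoxymethyl ether and the tert-butyl ester survive, loses HCl to iPr2NEt to give ketene 18, to which the quinuclidine nitrogen of the alkaloid adds to form a Z-configured ammonium enolate. LiClO4 ties this enolate to aldehyde 16 in a closed chair-like transition state, so that aldol addition and ring closure give the cis lactone (alkaloid/Lewis acid-catalysed ketene–aldehyde [2+2] cycloaddition). The alkaloid shields one enolate face and thereby sets both C3 (S) and C4 (R) of the lactone independently of the remote lactate centre.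

Step 12
Reactants: 19 tert-butyl (2R)-2-{[(2E)-3-{3-{[(3S,4R)-4-(3,4-diacetoxyphenyl)-2-oxooxetan-3-yl]oxy}-4-[(4-methoxyphenyl)methoxy]phenyl}prop-2-enoyl]oxy}-3-[3-methoxy-4-(methoxymethoxy)phenyl]propanoate
Product: 20 tert-butyl (2R)-2-{[(2E)-3-{3-{[(3S,4R)-4-(3,4-diacetoxyphenyl)-2-oxooxetan-3-yl]oxy}-4-hydroxyphenyl}prop-2-enoyl]oxy}-3-[3-methoxy-4-(methoxymethoxy)phenyl]propanoate
Conditions: DDQ, CH2Cl2/pH 7 phosphate buffer (10:1), 0 °C to rt
Reagents that add atoms: none
Why: Oxidation of the 4-methoxybenzyl ether by DDQ gives an oxocarbenium ion that water hydrolyses, releasing the O4 phenol at neutral pH, where the lactone, the acetates, the methoxymethyl ether and the tert-butyl ester are stable.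

Step 13
Reactants: 20 tert-butyl (2R)-2-{[(2E)-3-{3-{[(3S,4R)-4-(3,4-diacetoxyphenyl)-2-oxooxetan-3-yl]oxy}-4-hydroxyphenyl}prop-2-enoyl]oxy}-3-[3-methoxy-4-(methoxymethoxy)phenyl]propanoate
Product: 21 (2S,3S)-3-(3,4-diacetoxyphenyl)-7-[(1E)-3-{[(2R)-1-tert-butoxy-3-[3-methoxy-4-(methoxymethoxy)phenyl]-1-oxopropan-2-yl]oxy}-3-oxoprop-1-enyl]-2,3-dihydro-1,4-benzodioxine-2-carboxylic acid
Conditions: Cs2CO3 (1.2 equiv), MeCN (0.005 M), 0 °C to rt; cold 0.5 M HCl to pH 3
Reagents that add atoms: none
Why: Proposed new method: Cs2CO3 deprotonates the ring B phenol, the most acidic site of 20 because the para propenoate stabilises the anion, and this phenoxide (O4) attacks benzylic C3 of the lactone on the side opposite the ring oxygen, so that O4–C3 forms while the alkyl–oxygen bond breaks and the C2 carboxylate is set free, the strain of the four-membered ring providing the driving force. The closest known reaction type is the alkyl–oxygen (SN2) opening of β-lactones with inversion by weakly basic nucleophiles such as carboxylates, phenoxides, thiolates and azide; a tethered phenoxide attacking a secondary benzylic lactone carbon has no direct precedent. The dioxane ring closes in the 6-exo-tet mode, the departing oxygen lying outside the new ring, and the catechol-type O1···O4 distance places O4 close to the backside of the C3–O bond. C3 is the one stereocentre made here and its configuration is dictated by inversion of the (4R) lactone carbon fixed in step 11, whereas C2 is not involved and keeps its configuration, so the cis lactone becomes the cis (2S,3S) acid. The step needs attack at the alkyl carbon instead of the carbonyl: addition to the carbonyl gives a tetrahedral intermediate that should expel the stabilised phenoxide again sooner than the ring alkoxide, as is usual for weakly basic nucleophiles with β-lactones, while alkyl attack ends in a carboxylate and cannot revert. It also needs SN2 displacement and not ionisation at C3, which the two acetoxy groups secure by making ring C electron-poor. The product is a carboxylate whose C2–H is no longer acidic, so the cis acid cannot epimerise in the basic medium, and high dilution at low temperature keeps the phenoxide from taking an acetyl group from another molecule.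

Step 14
Reactants: 21 (2S,3S)-3-(3,4-diacetoxyphenyl)-7-[(1E)-3-{[(2R)-1-tert-butoxy-3-[3-methoxy-4-(methoxymethoxy)phenyl]-1-oxopropan-2-yl]oxy}-3-oxoprop-1-enyl]-2,3-dihydro-1,4-benzodioxine-2-carboxylic acid
Product: 22 (2S,3S)-7-[(1E)-3-{[(1R)-1-carboxy-2-(4-hydroxy-3-methoxyphenyl)ethyl]oxy}-3-oxoprop-1-enyl]-3-(3,4-diacetoxyphenyl)-2,3-dihydro-1,4-benzodioxine-2-carboxylic acid
Conditions: TFA/CH2Cl2 (1:3), H2O (5 equiv), 0 °C to rt
Reagents that add atoms: none
Why: Acidolysis: TFA ionises the tert-butyl ester with loss of 2-methylpropene and hydrolyses the methoxymethyl acetal. The acetates are deliberately still in place, so ring C stays electron-poor and the acid does not ionise the benzylic C3–O4 bond, which would erode the cis arrangement.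

Step 15
Reactants: 22 (2S,3S)-7-[(1E)-3-{[(1R)-1-carboxy-2-(4-hydroxy-3-methoxyphenyl)ethyl]oxy}-3-oxoprop-1-enyl]-3-(3,4-diacetoxyphenyl)-2,3-dihydro-1,4-benzodioxine-2-carboxylic acid
Product: 23 (2S,3S)-7-[(1E)-3-{[(1R)-1-carboxy-2-(4-hydroxy-3-methoxyphenyl)ethyl]oxy}-3-oxoprop-1-enyl]-3-(3,4-dihydroxyphenyl)-2,3-dihydro-1,4-benzodioxine-2-carboxylic acid
Conditions: hydrazine acetate (excess), DMF, argon, 0 °C to rt; dilute acid, reverse-phase chromatography
Reagents that add atoms: none
Why: Hydrazinolysis of the two aryl acetates, which as phenyl esters react much faster than the alkyl cinnamate. The buffered, near-neutral medium avoids phenoxide-driven opening at C3, and the reducing reagent protects the catechol from air oxidation.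

## Compound list

1 | 4-bromo-2-methoxyphenol | COc1cc(Br)ccc1O | starting material
2 | 4-bromo-2-methoxy-1-(methoxymethoxy)benzene | COCOc1ccc(Br)cc1OC | intermediate
3 | methyl (2R)-oxirane-2-carboxylate (methyl (R)-glycidate) | COC(=O)[C@H]1CO1 | starting material
4 | [3-methoxy-4-(methoxymethoxy)phenyl]magnesium bromide | COCOc1ccc([Mg]Br)cc1OC | intermediate (not isolated)
5 | methyl (2R)-2-hydroxy-3-[3-methoxy-4-(methoxymethoxy)phenyl]propanoate | COCOc1ccc(C[C@@H](O)C(=O)OC)cc1OC | intermediate
6 | (2R)-2-hydroxy-3-[3-methoxy-4-(methoxymethoxy)phenyl]propanoic acid | COCOc1ccc(C[C@@H](O)C(=O)O)cc1OC | intermediate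
7 | tert-butyl (2R)-2-hydroxy-3-[3-methoxy-4-(methoxymethoxy)phenyl]propanoate | COCOc1ccc(C[C@@H](O)C(=O)OC(C)(C)C)cc1OC | intermediate
8 | 2-(diethoxyphosphoryl)acetic acid | CCOP(=O)(CC(=O)O)OCC | starting material
9 | tert-butyl (2R)-2-[2-(diethoxyphosphoryl)acetoxy]-3-[3-methoxy-4-(methoxymethoxy)phenyl]propanoate | CCOP(=O)(CC(=O)O[C@H](Cc1ccc(OCOC)c(OC)c1)C(=O)OC(C)(C)C)OCC | intermediate
10 | 3,4-dihydroxybenzaldehyde | O=Cc1ccc(O)c(O)c1 | starting material
11 | 3-hydroxy-4-[(4-methoxyphenyl)methoxy]benzaldehyde | COc1ccc(COc2ccc(C=O)cc2O)cc1 | intermediate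
12 | prop-2-enyl 2-bromoacetate (allyl bromoacetate) | C=CCOC(=O)CBr | starting material
13 | prop-2-enyl 2-{5-formyl-2-[(4-methoxyphenyl)methoxy]phenoxy}acetate | C=CCOC(=O)COc1cc(C=O)ccc1OCc1ccc(OC)cc1 | intermediate
14 | tert-butyl (2R)-2-{[(2E)-3-{4-[(4-methoxyphenyl)methoxy]-3-[2-oxo-2-(prop-2-enyloxy)ethoxy]phenyl}prop-2-enoyl]oxy}-3-[3-methoxy-4-(methoxymethoxy)phenyl]propanoate | COc1cc(C[C@@H](OC(=O)/C=C/c2ccc(OCc3ccc(OC)cc3)c(OCC(=O)OCC=C)c2)C(=O)OC(C)(C)C)ccc1OCOC | intermediate
15 | 2-{5-[(1E)-3-{[(2R)-1-tert-butoxy-3-[3-methoxy-4-(methoxymethoxy)phenyl]-1-oxopropan-2-yl]oxy}-3-oxoprop-1-enyl]-2-[(4-methoxyphenyl)methoxy]phenoxy}acetic acid | COc1cc(C[C@@H](OC(=O)/C=C/c2ccc(OCc3ccc(OC)cc3)c(OCC(=O)O)c2)C(=O)OC(C)(C)C)ccc1OCOC | intermediate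
16 | 4-formyl-1,2-phenylene diacetate (3,4-diacetoxybenzaldehyde) | CC(=O)Oc1ccc(C=O)cc1OC(C)=O | intermediate
17 | 2-{5-[(1E)-3-{[(2R)-1-tert-butoxy-3-[3-methoxy-4-(methoxymethoxy)phenyl]-1-oxopropan-2-yl]oxy}-3-oxoprop-1-enyl]-2-[(4-methoxyphenyl)methoxy]phenoxy}acetyl chloride | COc1cc(C[C@@H](OC(=O)/C=C/c2ccc(OCc3ccc(OC)cc3)c(OCC(=O)Cl)c2)C(=O)OC(C)(C)C)ccc1OCOC | intermediate (not isolated)
18 | tert-butyl (2R)-2-{[(2E)-3-{4-[(4-methoxyphenyl)methoxy]-3-[(2-oxoethenyl)oxy]phenyl}prop-2-enoyl]oxy}-3-[3-methoxy-4-(methoxymethoxy)phenyl]propanoate (aryloxyketene) | COc1cc(C[C@@H](OC(=O)/C=C/c2ccc(OCc3ccc(OC)cc3)c(OC=C=O)c2)C(=O)OC(C)(C)C)ccc1OCOC | intermediate (not isolated)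
19 | tert-butyl (2R)-2-{[(2E)-3-{3-{[(3S,4R)-4-(3,4-diacetoxyphenyl)-2-oxooxetan-3-yl]oxy}-4-[(4-methoxyphenyl)methoxy]phenyl}prop-2-enoyl]oxy}-3-[3-methoxy-4-(methoxymethoxy)phenyl]propanoate (cis lactone) | COc1cc(C[C@@H](OC(=O)/C=C/c2ccc(OCc3ccc(OC)cc3)c(O[C@@H]3C(=O)O[C@@H]3c3ccc(OC(C)=O)c(OC(C)=O)c3)c2)C(=O)OC(C)(C)C)ccc1OCOC | intermediate
20 | tert-butyl (2R)-2-{[(2E)-3-{3-{[(3S,4R)-4-(3,4-diacetoxyphenyl)-2-oxooxetan-3-yl]oxy}-4-hydroxyphenyl}prop-2-enoyl]oxy}-3-[3-methoxy-4-(methoxymethoxy)phenyl]propanoate | COc1cc(C[C@@H](OC(=O)/C=C/c2ccc(O)c(O[C@@H]3C(=O)O[C@@H]3c3ccc(OC(C)=O)c(OC(C)=O)c3)c2)C(=O)OC(C)(C)C)ccc1OCOC | intermediate (precursor of the key step)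
21 | (2S,3S)-3-(3,4-diacetoxyphenyl)-7-[(1E)-3-{[(2R)-1-tert-butoxy-3-[3-methoxy-4-(methoxymethoxy)phenyl]-1-oxopropan-2-yl]oxy}-3-oxoprop-1-enyl]-2,3-dihydro-1,4-benzodioxine-2-carboxylic acid | COc1cc(C[C@@H](OC(=O)/C=C/c2ccc3c(c2)O[C@H](C(=O)O)[C@H](c2ccc(OC(C)=O)c(OC(C)=O)c2)O3)C(=O)OC(C)(C)C)ccc1OCOC | intermediate (product of the key step)
22 | (2S,3S)-7-[(1E)-3-{[(1R)-1-carboxy-2-(4-hydroxy-3-methoxyphenyl)ethyl]oxy}-3-oxoprop-1-enyl]-3-(3,4-diacetoxyphenyl)-2,3-dihydro-1,4-benzodioxine-2-carboxylic acid | COc1cc(C[C@@H](OC(=O)/C=C/c2ccc3c(c2)O[C@H](C(=O)O)[C@H](c2ccc(OC(C)=O)c(OC(C)=O)c2)O3)C(=O)O)ccc1O | intermediate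
23 | (2S,3S)-7-[(1E)-3-{[(1R)-1-carboxy-2-(4-hydroxy-3-methoxyphenyl)ethyl]oxy}-3-oxoprop-1-enyl]-3-(3,4-dihydroxyphenyl)-2,3-dihydro-1,4-benzodioxine-2-carboxylic acid | COc1cc(C[C@@H](OC(=O)/C=C/c2ccc3c(c2)O[C@H](C(=O)O)[C@H](c2ccc(O)c(O)c2)O3)C(=O)O)ccc1O | target

## Step count and least certain steps

Total step count: 15. Longest linear sequence: 12 steps (steps 1–5, 8, 9, 11–15).

**Step 13 (key step).** The phenoxide may add to the lactone carbonyl and expand the ring to a six-membered aryl lactone, whose free β-alkoxide can then fragment by retro-aldol cleavage. Partial ionisation at benzylic C3 would erode the cis relationship. Intermolecular acetyl transfer from ring C to O4 would block the nucleophile and make ring C electron-rich.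
Fallback (known chemistry; hydroxyl activation in place of strain release), setting out from lactone 19 and returning at 21:
- Alcoholysis of 19 with allyl alcohol under La(OtBu)3 catalysis (THF, 0 °C) should cleave the acyl–oxygen bond with retention at both centres and give tert-butyl (2R)-2-{[(2E)-3-{3-{[(2S,3R)-3-(3,4-diacetoxyphenyl)-3-hydroxy-1-oxo-1-(prop-2-enyloxy)propan-2-yl]oxy}-4-[(4-methoxyphenyl)methoxy]phenyl}prop-2-enoyl]oxy}-3-[3-methoxy-4-(methoxymethoxy)phenyl]propanoate F1. The strained, α-oxygenated lactone is expected to react before the aryl acetates.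
- DDQ in buffered CH2Cl2 would free O4 to give tert-butyl (2R)-2-{[(2E)-3-{3-{[(2S,3R)-3-(3,4-diacetoxyphenyl)-3-hydroxy-1-oxo-1-(prop-2-enyloxy)propan-2-yl]oxy}-4-hydroxyphenyl}prop-2-enoyl]oxy}-3-[3-methoxy-4-(methoxymethoxy)phenyl]propanoate F2.
- An intramolecular Mitsunobu etherification (PPh3, DIAD, toluene, 0 °C) would displace the activated benzylic hydroxyl by O4 with inversion and give prop-2-enyl (2S,3S)-3-(3,4-diacetoxyphenyl)-7-[(1E)-3-{[(2R)-1-tert-butoxy-3-[3-methoxy-4-(methoxymethoxy)phenyl]-1-oxopropan-2-yl]oxy}-3-oxoprop-1-enyl]-2,3-dihydro-1,4-benzodioxine-2-carboxylate F3, with the same cis configuration as 21.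
- Pd(PPh3)4 with PhSiH3 would remove the allyl group under neutral conditions, so the C2 ester is never exposed to base, and the route is rejoined at 21.

**Step 11.** The aryloxyketene may dimerise or react in an uncatalysed, unselective cycloaddition. The aryloxy oxygen can bind lithium and change the enolate geometry, which would lower the cis and facial selectivity, and the sense of induction is assumed by analogy. Because the (R)-lactate centre is already present, loss of facial control would show up as formation of a diastereomer.
Fallback (aldol addition and lactonisation in place of cycloaddition), setting out from acid 15 and returning at 19: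
- Thiophenol, DCC and DMAP would give S-phenyl 2-{5-[(1E)-3-{[(2R)-1-tert-butoxy-3-[3-methoxy-4-(methoxymethoxy)phenyl]-1-oxopropan-2-yl]oxy}-3-oxoprop-1-enyl]-2-[(4-methoxyphenyl)methoxy]phenoxy}ethanethioate F4.
- Its boron enolate would be formed with iPr2NEt and the enantiomer of 2-bromo-4,5-diphenyl-1,3-bis(4-methylbenzenesulfonyl)-1,3,2-diazaborolidine that delivers the (2S,3R) aldol (CH2Cl2, −78 °C). Addition to aldehyde 16 would give the syn aldol S-phenyl (2S,3R)-2-{5-[(1E)-3-{[(2R)-1-tert-butoxy-3-[3-methoxy-4-(methoxymethoxy)phenyl]-1-oxopropan-2-yl]oxy}-3-oxoprop-1-enyl]-2-[(4-methoxyphenyl)methoxy]phenoxy}-3-(3,4-diacetoxyphenyl)-3-hydroxypropanethioate F5.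
- Thiophile-induced lactonisation (Hg(OCOCF3)2, Na2HPO4, MeCN) would close the β-lactone with retention at both centres, so the syn aldol gives cis lactone 19. None of these reagents attacks the aryl acetates.

**Step 12.** Oxidative cleavage of an aryl 4-methoxybenzyl ether can be slow. During a long reaction DDQ may oxidise the benzylic CH2 of the electron-rich ring A, or the aqueous buffer may hydrolyse the lactone.
Fallback (acidolytic unmasking and earlier global deprotection), setting out from 19 and returning at 22:
- TFA/CH2Cl2 with pentamethylbenzene at 0 °C would remove the 4-methoxybenzyl ether, the tert-butyl ester and the methoxymethyl ether together. The acetates keep the lactone from ionising. The product would be (2R)-2-{[(2E)-3-{3-{[(3S,4R)-4-(3,4-diacetoxyphenyl)-2-oxooxetan-3-yl]oxy}-4-hydroxyphenyl}prop-2-enoyl]oxy}-3-(4-hydroxy-3-methoxyphenyl)propanoic acid F6.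
- Cs2CO3 (about 3.3 equiv) in MeCN/DMF at high dilution would then perform the ring closure of step 13 on the trianion, in which only O4 can reach C3 intramolecularly. Acidification gives 22, from which step 15 follows.

**Step 15.** Hydrazine may add to the propenoate in a conjugate sense or attack its ester carbonyl if the acetates cleave slowly in the presence of two free carboxylic acids. The catechol may oxidise during work-up, and separating the polar diacid from hydrazinium salts may cost material.
Fallback (reversed order of deprotection, different intermediate), setting out from 21 and returning at 23: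
- Hydrazine acetate in DMF would first remove the acetates from 21, which is still lipophilic and has only one acid group, giving (2S,3S)-7-[(1E)-3-{[(2R)-1-tert-butoxy-3-[3-methoxy-4-(methoxymethoxy)phenyl]-1-oxopropan-2-yl]oxy}-3-oxoprop-1-enyl]-3-(3,4-dihydroxyphenyl)-2,3-dihydro-1,4-benzodioxine-2-carboxylic acid F7, which can be extracted and chromatographed.
- A short treatment with TFA/CH2Cl2 at 0 °C would then release 23, leaving only volatile by-products. The price is that ring C is a free catechol during the acid step, so the exposure has to be brief to keep C3 from ionising.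

## Further compounds

F1 | step 13 | tert-butyl (2R)-2-{[(2E)-3-{3-{[(2S,3R)-3-(3,4-diacetoxyphenyl)-3-hydroxy-1-oxo-1-(prop-2-enyloxy)propan-2-yl]oxy}-4-[(4-methoxyphenyl)methoxy]phenyl}prop-2-enoyl]oxy}-3-[3-methoxy-4-(methoxymethoxy)phenyl]propanoate | COc1cc(C[C@@H](OC(=O)/C=C/c2ccc(OCc3ccc(OC)cc3)c(O[C@@H]([C@H](O)c3ccc(OC(C)=O)c(OC(C)=O)c3)C(=O)OCC=C)c2)C(=O)OC(C)(C)C)ccc1OCOC
F2 | step 13 | tert-butyl (2R)-2-{[(2E)-3-{3-{[(2S,3R)-3-(3,4-diacetoxyphenyl)-3-hydroxy-1-oxo-1-(prop-2-enyloxy)propan-2-yl]oxy}-4-hydroxyphenyl}prop-2-enoyl]oxy}-3-[3-methoxy-4-(methoxymethoxy)phenyl]propanoate | COc1cc(C[C@@H](OC(=O)/C=C/c2ccc(O)c(O[C@@H]([C@H](O)c3ccc(OC(C)=O)c(OC(C)=O)c3)C(=O)OCC=C)c2)C(=O)OC(C)(C)C)ccc1OCOC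
F3 | step 13 | prop-2-enyl (2S,3S)-3-(3,4-diacetoxyphenyl)-7-[(1E)-3-{[(2R)-1-tert-butoxy-3-[3-methoxy-4-(methoxymethoxy)phenyl]-1-oxopropan-2-yl]oxy}-3-oxoprop-1-enyl]-2,3-dihydro-1,4-benzodioxine-2-carboxylate | COc1cc(C[C@@H](OC(=O)/C=C/c2ccc3c(c2)O[C@H](C(=O)OCC=C)[C@H](c2ccc(OC(C)=O)c(OC(C)=O)c2)O3)C(=O)OC(C)(C)C)ccc1OCOC
F4 | step 11 | S-phenyl 2-{5-[(1E)-3-{[(2R)-1-tert-butoxy-3-[3-methoxy-4-(methoxymethoxy)phenyl]-1-oxopropan-2-yl]oxy}-3-oxoprop-1-enyl]-2-[(4-methoxyphenyl)methoxy]phenoxy}ethanethioate | COc1cc(C[C@@H](OC(=O)/C=C/c2ccc(OCc3ccc(OC)cc3)c(OCC(=O)Sc3ccccc3)c2)C(=O)OC(C)(C)C)ccc1OCOC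
F5 | step 11 | S-phenyl (2S,3R)-2-{5-[(1E)-3-{[(2R)-1-tert-butoxy-3-[3-methoxy-4-(methoxymethoxy)phenyl]-1-oxopropan-2-yl]oxy}-3-oxoprop-1-enyl]-2-[(4-methoxyphenyl)methoxy]phenoxy}-3-(3,4-diacetoxyphenyl)-3-hydroxypropanethioate | COc1cc(C[C@@H](OC(=O)/C=C/c2ccc(OCc3ccc(OC)cc3)c(O[C@@H]([C@H](O)c3ccc(OC(C)=O)c(OC(C)=O)c3)C(=O)Sc3ccccc3)c2)C(=O)OC(C)(C)C)ccc1OCOC
F6 | step 12 | (2R)-2-{[(2E)-3-{3-{[(3S,4R)-4-(3,4-diacetoxyphenyl)-2-oxooxetan-3-yl]oxy}-4-hydroxyphenyl}prop-2-enoyl]oxy}-3-(4-hydroxy-3-methoxyphenyl)propanoic acid | COc1cc(C[C@@H](OC(=O)/C=C/c2ccc(O)c(O[C@@H]3C(=O)O[C@@H]3c3ccc(OC(C)=O)c(OC(C)=O)c3)c2)C(=O)O)ccc1O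
F7 | step 15 | (2S,3S)-7-[(1E)-3-{[(2R)-1-tert-butoxy-3-[3-methoxy-4-(methoxymethoxy)phenyl]-1-oxopropan-2-yl]oxy}-3-oxoprop-1-enyl]-3-(3,4-dihydroxyphenyl)-2,3-dihydro-1,4-benzodioxine-2-carboxylic acid | COc1cc(C[C@@H](OC(=O)/C=C/c2ccc3c(c2)O[C@H](C(=O)O)[C@H](c2ccc(O)c(O)c2)O3)C(=O)OC(C)(C)C)ccc1OCOC
A1 | alternative 1 | methyl (2R,3S)-3-[3,4-bis(methoxymethoxy)phenyl]-2-[(tert-butyldimethylsilyloxy)methyl]-2,3-dihydro-1,4-benzodioxine-7-carboxylate | COC(=O)c1ccc2c(c1)O[C@H](CO[Si](C)(C)C(C)(C)C)[C@H](c1ccc(OCOC)c(OCOC)c1)O2
A2 | alternative 2 | prop-2-enyl (2S,3S)-3-[3,4-bis(prop-2-enyloxy)phenyl]-7-formyl-2,3-dihydro-1,4-benzodioxine-2-carboxylate | O=Cc1ccc2c(c1)O[C@H](C(=O)OCC=C)[C@H](c1ccc(OCC=C)c(OCC=C)c1)O2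
A3 | alternative 3 | tert-butyl (2S,3S)-3-[3,4-bis(tert-butyldimethylsilyloxy)phenyl]-7-{(E)-3-[(R)-1-tert-butoxy-3-(4-(tert-butyldimethylsilyloxy)-3-methoxyphenyl)-1-oxopropan-2-yl]oxy-3-oxoprop-1-enyl}-2,3-dihydro-1,4-benzodioxine-2-carboxylate | COc1cc(C[C@@H](OC(=O)/C=C/c2ccc3c(c2)O[C@H](C(=O)OC(C)(C)C)[C@H](c2ccc(O[Si](C)(C)C(C)(C)C)c(O[Si](C)(C)C(C)(C)C)c2)O3)C(=O)OC(C)(C)C)ccc1O[Si](C)(C)C(C)(C)C
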